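The nine O–alkyl bonds are cut first (global dealkylation). Next come the O–C(ring B) bond of the B–O–C bridge and the O–C(ring B) bond of the A–O–B bridge (both Ullmann). Last are the ring D bonds C2'–C3' and C4'–C5', with ring D numbered from C1', the carbon bonded to C1 of ring C.
Enabling feature: ring D is a 2-arylphloroglucinol, so C1' lies between the oxygenated carbons C2' and C6' and faces the third oxygen at C4'. Atoms C1', C6', C5' and C2' map onto C4 (aryl), C3 (OEt), C2 and C1 (C=O) of a 4-aryl-3-ethoxycyclobutenone, and C3'–C4' maps onto HC≡C–OEt.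
Forward: rings A, B and C are bought as benzenes. Ring C gains its fourth oxygen (Dakin, then benzyl), a formyl group and one more carbon, and the derived arylketene adds ethoxyacetylene to give the four-membered ring.
A second ethoxyacetylene expands that ring to ring D around the existing C1–C1' bond, so the tetra-ortho-oxygenated biaryl bond is never made by coupling. Methylation, debenzylation, coupling to the A–O–B bromide and BBr3 complete the chain D–C–O–B–O–A.
Stereochemistry: the target has no stereocentre and, ring D being symmetric, no stereogenic axis. The sp3 centres on the way (C4 of the cyclobutenone and two transient ones) are racemic and vanish on aromatisation.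

Key step: step 8

Remark on the chemistry: the biaryl intermediates between the key step and the last step carry different groups at C2' and C6', so their hindered axis may be stereogenic. They are carried as racemates, which has no consequence because the axis is no longer stereogenic in the target.

Step 1
Reactants: 1 2,4,6-trimethoxybenzaldehyde
Product: 3 2,4,6-trimethoxyphenol, via aryl formate 2 (not isolated)
Conditions: 30% aq H2O2 (1.2 equiv), cat. H2SO4, MeOH, rt
Reagents that add atoms: hydrogen peroxide, OO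
Why: Acid-catalysed Dakin (Baeyer–Villiger-type) oxidation, in which the electron-rich aryl group migrates from carbon to oxygen in the peroxide adduct and formate 2 is methanolysed in the same flask.

Step 2
Reactants: 3 2,4,6-trimethoxyphenol
Product: 4 2-(benzyloxy)-1,3,5-trimethoxybenzene
Conditions: BnBr, K2CO3, DMF, rt, N2
Reagents that add atoms: benzyl bromide, BrCc1ccccc1
Why: Williamson ether synthesis on an oxidation-prone phenol that is alkylated at once, benzyl being the one group that can later be removed beside methyl and ethyl ethers.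

Step 3
Reactants: 4 2-(benzyloxy)-1,3,5-trimethoxybenzene
Product: 6 3-(benzyloxy)-2,4,6-trimethoxybenzaldehyde, via aryl iminium salt 5 (not isolated)
Conditions: POCl3, DMF, 0 °C to rt; then aq NaOAc
Reagents that add atoms: N,N-dimethylformamide, CN(C)C=O; water, O
Why: Vilsmeier–Haack formylation, in which the two free ring positions of 4 are equivalent by symmetry and each lies between two methoxy groups, so a single aldehyde should result after hydrolysis of 5.

Step 4
Reactants: 6 3-(benzyloxy)-2,4,6-trimethoxybenzaldehyde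
Product: 7 2-(benzyloxy)-1,3,5-trimethoxy-4-(2-methoxyethenyl)benzene (E/Z mixture)
Conditions: MeOCH2PPh3Cl, KOtBu, THF, 0 °C to rt
Reagents that add atoms: (methoxymethyl)triphenylphosphonium chloride, COC[P+](c1ccccc1)(c1ccccc1)c1ccccc1.[Cl-]
Why: Wittig methoxymethylenation with a small non-stabilised ylide that adds even to di-ortho-substituted benzaldehydes, the alkene geometry being irrelevant because both isomers lead to the same aldehyde.

Step 5
Reactants: 7 2-(benzyloxy)-1,3,5-trimethoxy-4-(2-methoxyethenyl)benzene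
Product: 8 2-[3-(benzyloxy)-2,4,6-trimethoxyphenyl]acetaldehyde
Conditions: 2 M aq HCl, THF, rt
Reagents that add atoms: water, O
Why: Acid hydrolysis of an enol ether (protonation at the benzylic carbon, capture of the oxocarbenium ion by water), to which aryl methyl and benzyl ethers are inert at room temperature.

Step 6
Reactants: 8 2-[3-(benzyloxy)-2,4,6-trimethoxyphenyl]acetaldehyde
Product: 9 2-[3-(benzyloxy)-2,4,6-trimethoxyphenyl]acetic acid
Conditions: NaClO2, NaH2PO4, 2-methyl-2-butene (20 equiv), t-BuOH/H2O, 0 °C to rt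
Reagents that add atoms: sodium chlorite, [Na+].[O-]Cl=O
Why: Pinnick oxidation, which converts the aldehyde without touching the benzyl ether, while the large excess of alkene traps HOCl before it can chlorinate the free C5 position of ring C.

Step 7
Reactants: 9 2-[3-(benzyloxy)-2,4,6-trimethoxyphenyl]acetic acid; 10 ethoxyacetylene
Product: 13 rac-4-[3-(benzyloxy)-2,4,6-trimethoxyphenyl]-3-ethoxycyclobut-2-en-1-one, via arylacetyl chloride 11 (not isolated), via arylketene 12 (not isolated)
Conditions: (COCl)2, cat. DMF, CH2Cl2, 0 °C to rt, evaporate; then added over 4 h to 10 (5 equiv), Et3N (1.5 equiv), Et2O, 0 °C to rt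
Reagents that add atoms: none
Why: Dehydrochlorination of an acyl chloride to an aldoketene and its (2+2) cycloaddition to an alkoxyacetylene is a known route to 3-alkoxycyclobutenones; the nucleophilic CH terminus of 10 attacks the ketene carbonyl carbon, which places OEt at C3 and the aryl group at the racemic C4, while slow addition into excess 10 and the two ortho methoxy groups hold back ketene dimerisation.

Step 8
Reactants: 13 rac-4-[3-(benzyloxy)-2,4,6-trimethoxyphenyl]-3-ethoxycyclobut-2-en-1-one; 10 ethoxyacetylene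
Product: 18 2-[3-(benzyloxy)-2,4,6-trimethoxyphenyl]-3,5-diethoxyphenol, via vinylketene 14 (not isolated), via alkenylcyclobutenone 15 (not isolated), via dienylketene 16 (not isolated), via cyclohexadienone 17 (not isolated)
Conditions: 10 (5 equiv), toluene (0.5 M), sealed tube, 80 °C, then 110 °C
Reagents that add atoms: none
Why: Proposed new method: heating opens 13 by a conrotatory 4π electrocyclic reaction (C1–C4 breaks, the aryl group turns outward) to vinylketene 14, the ketene C=C of 14 adds 10 in a (2+2) cycloaddition to give 15, a second reversible 4π opening gives dienylketene 16, and 6π closure followed by tautomerisation of dienone 17 gives phenol 18. The closest known reaction type is the Danheiser benzannulation of alkyl-substituted cyclobutenones with alkoxy- or siloxyalkynes, and the untested element is a cyclobutenone that is both a vinylogous ester (3-OEt) and 4-aryl-substituted. Ring D, the only ring formed, closes by a disrotatory 6π electrocyclisation that rejoins the former carbonyl carbon to the aryl-bearing carbon, so that in sum the alkyne is inserted between old C1 and C2 and the new bonds are C2'–C3' and C4'–C5'. No stereocentre is created, since the racemic C4 centre of 13 and the centres of 15 and 17 all end as sp2 carbons of ring D. The selectivity needed is regiochemical: the ynol ether is polarised so that its unsubstituted carbon attacks the ketene carbonyl carbon, which puts the alkyne oxygen at C4' para to ring C and leaves C1' between C2'–OH and C6'–OEt. Closure of 14 onto ring C, the usual fate of 4-arylcyclobutenones, cannot lead to a naphthol because both ortho carbons of ring C bear OMe, and the donor aryl group at C4 should offset the ground-state stabilisation by the 3-ethoxy group, so that opening sets in below the temperature at which 10 loses ethylene by a retro-ene reaction.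

Step 9
Reactants: 18 2-[3-(benzyloxy)-2,4,6-trimethoxyphenyl]-3,5-diethoxyphenol
Product: 19 3-(benzyloxy)-2',4'-diethoxy-2,4,6,6'-tetramethoxy-1,1'-biphenyl
Conditions: MeI, K2CO3, DMF, 40 °C
Reagents that add atoms: iodomethane, CI
Why: Williamson O-methylation caps the only free hydroxyl, so that the later ether coupling meets a single phenol.

Step 10
Reactants: 19 3-(benzyloxy)-2',4'-diethoxy-2,4,6,6'-tetramethoxy-1,1'-biphenyl
Product: 20 2',4'-diethoxy-2,4,6,6'-tetramethoxy-[1,1'-biphenyl]-3-ol
Conditions: H2 (1 atm), 10% Pd/C, EtOAc/EtOH, rt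
Reagents that add atoms: none
Why: Catalytic hydrogenolysis cleaves only the benzylic C–O bond, since methyl and ethyl aryl ethers and the arene rings are untouched at atmospheric pressure.

Step 11
Reactants: 21 3,5-dimethoxyphenol; 22 1,3-dibromo-5-methoxybenzene
Product: 23 1-bromo-3-(3,5-dimethoxyphenoxy)-5-methoxybenzene
Conditions: 22 (3 equiv), CuI (10 mol%), N,N-dimethylglycine hydrochloride (30 mol%), Cs2CO3, 1,4-dioxane, 90 °C
Reagents that add atoms: none
Why: Ligand-accelerated Ullmann diaryl ether synthesis with an unhindered phenol, in which the excess of the symmetric dibromide keeps the reaction at monosubstitution and unreacted 22 can be recovered.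

Step 12
Reactants: 20 2',4'-diethoxy-2,4,6,6'-tetramethoxy-[1,1'-biphenyl]-3-ol; 23 1-bromo-3-(3,5-dimethoxyphenoxy)-5-methoxybenzene
Product: 24 3-[3-(3,5-dimethoxyphenoxy)-5-methoxyphenoxy]-2',4'-diethoxy-2,4,6,6'-tetramethoxy-1,1'-biphenyl
Conditions: CuI (20 mol%), picolinic acid (40 mol%), K3PO4, DMSO, 100 °C, Ar
Reagents that add atoms: none
Why: Ullmann diaryl ether coupling under the CuI/picolinic acid conditions known for 2,6-disubstituted phenols, and because 20 has one OH and 23 one C–Br bond only the B–O–C ether can form.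

Step 13
Reactants: 24 3-[3-(3,5-dimethoxyphenoxy)-5-methoxyphenoxy]-2',4'-diethoxy-2,4,6,6'-tetramethoxy-1,1'-biphenyl
Product: 25 3-[3-(3,5-dihydroxyphenoxy)-5-hydroxyphenoxy]-[1,1'-biphenyl]-2,2',4,4',6,6'-hexaol (CNP0133338.0)
Conditions: BBr3 (25 equiv), CH2Cl2, −78 °C to rt, Ar; then H2O, 0 °C
Reagents that add atoms: none
Why: Lewis-acid dealkylation of aryl alkyl ethers, in which bromide attacks the sp3 carbon of each boron-complexed ether, so that seven methyl and two (slower) ethyl groups leave while the diaryl ether and biaryl bonds offer no such carbon and persist.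

Compound list
1 | 2,4,6-trimethoxybenzaldehyde | COc1cc(OC)c(C=O)c(OC)c1 | starting material
2 | 2,4,6-trimethoxyphenyl formate | COc1cc(OC)c(OC=O)c(OC)c1 | intermediate
3 | 2,4,6-trimethoxyphenol | COc1cc(OC)c(O)c(OC)c1 | intermediate
4 | 2-(benzyloxy)-1,3,5-trimethoxybenzene | COc1cc(OC)c(OCc2ccccc2)c(OC)c1 | intermediate
5 | N-[3-(benzyloxy)-2,4,6-trimethoxybenzylidene]-N-methylmethanaminium dichlorophosphate | C[N+](C)=Cc1c(OC)cc(OC)c(OCc2ccccc2)c1OC.[O-]P(=O)(Cl)Cl | intermediate
6 | 3-(benzyloxy)-2,4,6-trimethoxybenzaldehyde | O=Cc1c(OC)cc(OC)c(OCc2ccccc2)c1OC | intermediate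
7 | 2-(benzyloxy)-1,3,5-trimethoxy-4-(2-methoxyethenyl)benzene (E/Z mixture) | COC=Cc1c(OC)cc(OC)c(OCc2ccccc2)c1OC | intermediate
8 | 2-[3-(benzyloxy)-2,4,6-trimethoxyphenyl]acetaldehyde | O=CCc1c(OC)cc(OC)c(OCc2ccccc2)c1OC | intermediate
9 | 2-[3-(benzyloxy)-2,4,6-trimethoxyphenyl]acetic acid | OC(=O)Cc1c(OC)cc(OC)c(OCc2ccccc2)c1OC | intermediate
10 | ethoxyacetylene | CCOC#C | starting material
11 | 2-[3-(benzyloxy)-2,4,6-trimethoxyphenyl]acetyl chloride | ClC(=O)Cc1c(OC)cc(OC)c(OCc2ccccc2)c1OC | intermediate
12 | 2-[3-(benzyloxy)-2,4,6-trimethoxyphenyl]ethen-1-one (arylketene) | O=C=Cc1c(OC)cc(OC)c(OCc2ccccc2)c1OC | intermediate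
13 | rac-4-[3-(benzyloxy)-2,4,6-trimethoxyphenyl]-3-ethoxycyclobut-2-en-1-one | CCOC1=CC(=O)C1c1c(OC)cc(OC)c(OCc2ccccc2)c1OC | intermediate
14 | (3Z)-4-[3-(benzyloxy)-2,4,6-trimethoxyphenyl]-3-ethoxybuta-1,3-dien-1-one | O=C=C/C(OCC)=C/c1c(OC)cc(OC)c(OCc2ccccc2)c1OC | intermediate
15 | rac-4-{(Z)-2-[3-(benzyloxy)-2,4,6-trimethoxyphenyl]-1-ethoxyethenyl}-3-ethoxycyclobut-2-en-1-one | CCOC1=CC(=O)C1/C(OCC)=C/c1c(OC)cc(OC)c(OCc2ccccc2)c1OC | intermediate
16 | (3E,5Z)-6-[3-(benzyloxy)-2,4,6-trimethoxyphenyl]-3,5-diethoxyhexa-1,3,5-trien-1-one | O=C=C/C(OCC)=C\C(OCC)=C\c1c(OC)cc(OC)c(OCc2ccccc2)c1OC | intermediate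
17 | rac-6-[3-(benzyloxy)-2,4,6-trimethoxyphenyl]-3,5-diethoxycyclohexa-2,4-dien-1-one | CCOC1=CC(=O)C(c2c(OC)cc(OC)c(OCc3ccccc3)c2OC)C(OCC)=C1 | intermediate
18 | 2-[3-(benzyloxy)-2,4,6-trimethoxyphenyl]-3,5-diethoxyphenol | CCOc1cc(O)c(-c2c(OC)cc(OC)c(OCc3ccccc3)c2OC)c(OCC)c1 | intermediate
19 | 3-(benzyloxy)-2',4'-diethoxy-2,4,6,6'-tetramethoxy-1,1'-biphenyl | CCOc1cc(OC)c(-c2c(OC)cc(OC)c(OCc3ccccc3)c2OC)c(OCC)c1 | intermediate
20 | 2',4'-diethoxy-2,4,6,6'-tetramethoxy-[1,1'-biphenyl]-3-ol | CCOc1cc(OC)c(-c2c(OC)cc(OC)c(O)c2OC)c(OCC)c1 | intermediate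
21 | 3,5-dimethoxyphenol | COc1cc(O)cc(OC)c1 | starting material
22 | 1,3-dibromo-5-methoxybenzene | COc1cc(Br)cc(Br)c1 | starting material
23 | 1-bromo-3-(3,5-dimethoxyphenoxy)-5-methoxybenzene | COc1cc(Br)cc(Oc2cc(OC)cc(OC)c2)c1 | intermediate
24 | 3-[3-(3,5-dimethoxyphenoxy)-5-methoxyphenoxy]-2',4'-diethoxy-2,4,6,6'-tetramethoxy-1,1'-biphenyl | CCOc1cc(OC)c(-c2c(OC)cc(OC)c(Oc3cc(OC)cc(Oc4cc(OC)cc(OC)c4)c3)c2OC)c(OCC)c1 | intermediate
25 | 3-[3-(3,5-dihydroxyphenoxy)-5-hydroxyphenoxy]-[1,1'-biphenyl]-2,2',4,4',6,6'-hexaol | Oc1cc(O)cc(Oc2cc(O)cc(Oc3c(O)cc(O)c(-c4c(O)cc(O)cc4O)c3O)c2)c1 | target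

Total step count: 13.
Longest linear sequence: 12 steps (steps 1 to 10, 12 and 13, from 1).

Steps most likely to fail

Step 8. The vinylogous-ester resonance may keep the four-membered ring closed up to temperatures at which ethoxyacetylene fragments. The vinylketene may also be lost to O-acylation of phenol already formed or to oligomerisation. The fallback makes the C1–C1' bond by known cross-coupling; it sets out from 4 and comes back to the route at 25.
- Bromination of 4 with N-bromosuccinimide in MeCN at 0 °C should give 1-(benzyloxy)-3-bromo-2,4,6-trimethoxybenzene F1.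
- Suzuki–Miyaura coupling of F1 with an excess of commercial 2,4,6-trimethoxyphenylboronic acid should give 3-(benzyloxy)-2,2',4,4',6,6'-hexamethoxy-1,1'-biphenyl F2. The conditions (Pd(OAc)2, SPhos, K3PO4, toluene/H2O, 100 °C) are known for tetra-ortho-substituted biaryls.
- Hydrogenolysis as in step 10 gives 2,2',4,4',6,6'-hexamethoxy-[1,1'-biphenyl]-3-ol F3.
- Coupling with 23 as in step 12 gives 3-[3-(3,5-dimethoxyphenoxy)-5-methoxyphenoxy]-2,2',4,4',6,6'-hexamethoxy-1,1'-biphenyl F4.
- BBr3 as in step 13 then delivers 25.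

Step 7. Three processes may consume the material: amine-promoted dimerisation of the aldoketene, acylation of the enolisable cyclobutenone by further ketene, and lactonisation of the acyl chloride onto an ortho methoxy oxygen with loss of its methyl group. The fallback generates the same ketene without base, by Wolff rearrangement; it sets out from 6 and comes back at 13.
- Pinnick oxidation of 6 gives 3-(benzyloxy)-2,4,6-trimethoxybenzoic acid F5.
- (COCl)2 with cat. DMF gives 3-(benzyloxy)-2,4,6-trimethoxybenzoyl chloride F6.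
- Excess diazomethane in Et2O at 0 °C (the first stage of an Arndt–Eistert sequence) gives 1-[3-(benzyloxy)-2,4,6-trimethoxyphenyl]-2-diazoethan-1-one F7.
- Irradiation of F7 (Pyrex-filtered Hg lamp, CH2Cl2, rt) in the presence of 10 (5 equiv) expels nitrogen and gives arylketene 12 at low stationary concentration. Capture of 12 by 10 gives 13.

Step 12. C–O bond formation at a phenoxide flanked by two methoxy groups may be slow. Reductive loss of bromine from the aryl bromide and oxidation of the electron-rich phenoxide could then take over. The fallback forms the hindered ether bond without metal, by ligand coupling at trivalent iodine, and attaches ring A afterwards; it sets out from 20 and comes back at 24.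
- Commercial 1-bromo-3-iodo-5-methoxybenzene is oxidised with mCPBA and BF3·OEt2 in CH2Cl2.
- Treatment with 4-methoxyphenylboronic acid at 0 °C then gives (3-bromo-5-methoxyphenyl)(4-methoxyphenyl)iodonium tetrafluoroborate F8.
- With 20 and KOtBu in THF at 0 to 40 °C, the less electron-rich aryl group of F8 is transferred to oxygen. This gives 3-(3-bromo-5-methoxyphenoxy)-2',4'-diethoxy-2,4,6,6'-tetramethoxy-1,1'-biphenyl F9.
- Ullmann coupling of F9 with the unhindered phenol 21 under the conditions of step 11 gives 24.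

Further compounds
F1 | step 8 | 1-(benzyloxy)-3-bromo-2,4,6-trimethoxybenzene | COc1cc(OC)c(OCc2ccccc2)c(OC)c1Br
F2 | step 8 | 3-(benzyloxy)-2,2',4,4',6,6'-hexamethoxy-1,1'-biphenyl | COc1cc(OC)c(-c2c(OC)cc(OC)c(OCc3ccccc3)c2OC)c(OC)c1
F3 | step 8 | 2,2',4,4',6,6'-hexamethoxy-[1,1'-biphenyl]-3-ol | COc1cc(OC)c(-c2c(OC)cc(OC)c(O)c2OC)c(OC)c1
F4 | step 8 | 3-[3-(3,5-dimethoxyphenoxy)-5-methoxyphenoxy]-2,2',4,4',6,6'-hexamethoxy-1,1'-biphenyl | COc1cc(OC)c(-c2c(OC)cc(OC)c(Oc3cc(OC)cc(Oc4cc(OC)cc(OC)c4)c3)c2OC)c(OC)c1
F5 | step 7 | 3-(benzyloxy)-2,4,6-trimethoxybenzoic acid | OC(=O)c1c(OC)cc(OC)c(OCc2ccccc2)c1OC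
F6 | step 7 | 3-(benzyloxy)-2,4,6-trimethoxybenzoyl chloride | ClC(=O)c1c(OC)cc(OC)c(OCc2ccccc2)c1OC
F7 | step 7 | 1-[3-(benzyloxy)-2,4,6-trimethoxyphenyl]-2-diazoethan-1-one | [N-]=[N+]=CC(=O)c1c(OC)cc(OC)c(OCc2ccccc2)c1OC
F8 | step 12 | (3-bromo-5-methoxyphenyl)(4-methoxyphenyl)iodonium tetrafluoroborate | COc1ccc([I+]c2cc(Br)cc(OC)c2)cc1.F[B-](F)(F)F
F9 | step 12 | 3-(3-bromo-5-methoxyphenoxy)-2',4'-diethoxy-2,4,6,6'-tetramethoxy-1,1'-biphenyl | CCOc1cc(OC)c(-c2c(OC)cc(OC)c(Oc3cc(Br)cc(OC)c3)c2OC)c(OCC)c1
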